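**Retrosynthetic overview**
1. 33 ⇒ 32 ⇒ 30: the last operations are cleavage of the two C4 silyl ethers and enolate hydroxylation at C15′ of one lactone of a C2-symmetric bis-cembranolide.
2. Feature used: in each 14-membered carbocycle (C1–C14), C13 and C14 are adjacent CH2 groups between the epoxide carbon C12 and the lactone-bearing methine C1. Both C13–C14 bonds are therefore traced back to C13=C14 alkenes (30 ⇒ 29 ⇒ 27), formed by a twofold ring-closing metathesis of C1 vinyl groups with 12-methyl-12-vinyl epoxides and then saturated by diimide beside the C7=C8 alkenes.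
3. 27 ⇒ 23 ⇒ 18: vinyl epoxides from C13 epoxy aldehydes (Sharpless epoxidation, oxidation, methylenation). The C15–C17–C17′–C15′ link comes from twofold alkylation of a δ-lactone enolate with ethane-1,2-diyl bis(triflate), anti to the C1 vinyl group.
4. 18 ⇒ 16 ⇒ 13 ⇒ 1: δ-lactone (O–C3–C2–C1–C15–C16) by acrylate ring-closing metathesis and anti vinyl conjugate addition. The C3/C4 diol comes from Sharpless epoxidation of nerol and inverting hydrolysis at C4; C9–C13 from allylic oxidation, nitrile homologation and Wittig olefination.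
5. Ring order: the two δ-lactones first (step 14), then both 14-membered rings in one operation (step 22).

Key step: step 22

Remark on numbering: cembrane locants are used in both halves (C1 ring CH bearing C15; C3 lactone O–CH; C4 carbinol carbon; C7=C8; C11/C12 epoxide; C15 lactone α-carbon; C16 lactone C=O; C17/C17′ linker CH2; primed locants for the half with the C15′ hydroxyl).
Assumption: the SMILES string is taken as the absolute configuration, that is 1R,3S,4S,11S,12S,15S and 1′R,3′S,4′S,11′S,12′S,15′S, with both C7=C8 alkenes E.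
Remark: in the twofold steps 18–21, 23 and 25 the two identical sites react independently and the half-converted species is not numbered; it is numbered in steps 17 and 22.

**Route**

Step 1
Reactants: 1 nerol
Product: 2 (2S,3R)-2,3-epoxynerol
Conditions: Ti(OiPr)4 (5 mol %), L-(+)-diethyl tartrate (7.5 mol %), t-BuOOH, 4 Å molecular sieves, CH2Cl2, −20 °C
Reagents that add atoms: tert-butyl hydroperoxide, CC(C)(C)OO
Why: Sharpless asymmetric epoxidation of the Z allylic alcohol, in which the L-(+)-tartrate titanium catalyst should deliver oxygen to the face that gives the (2S,3R)-epoxide, fixing C3 as S and placing C4 for the inversion of step 11.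

Step 2
Reactants: 2 (2S,3R)-2,3-epoxynerol
Product: 3 [(2S,3R)-3-methyl-3-(4-methylpent-3-en-1-yl)oxiran-2-yl]methyl 4-methylbenzenesulfonate
Conditions: TsCl, Et3N, DMAP (cat.), CH2Cl2, 0 °C
Reagents that add atoms: 4-methylbenzenesulfonyl chloride, Cc1ccc(S(=O)(=O)Cl)cc1
Why: Sulfonylation of the primary alcohol under basic conditions leaves the epoxide and both stereocentres untouched.

Step 3
Reactants: 3 epoxy tosylate
Product: 4 (2S,3R)-3-methyl-3-(4-methylpent-3-en-1-yl)-2-(prop-2-en-1-yl)oxirane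
Conditions: CH2=CHMgBr, CuI (10 mol %), THF, −40 to −10 °C
Reagents that add atoms: vinylmagnesium bromide, C=C[Mg]Br
Why: Copper-catalysed coupling of a Grignard reagent with a primary tosylate (Fouquet–Schlosser type) should outrun attack on the hindered trisubstituted epoxide and brings in C1 as the alkene for step 14.

Step 4
Reactants: 4 allyl epoxide
Product: 5 (2E)-2-methyl-5-[(2R,3S)-2-methyl-3-(prop-2-en-1-yl)oxiran-2-yl]pent-2-en-1-ol
Conditions: SeO2 (cat.), t-BuOOH, salicylic acid (cat.), CH2Cl2, 0 °C to rt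
Reagents that add atoms: tert-butyl hydroperoxide, CC(C)(C)OO
Why: SeO2-catalysed allylic oxidation (ene reaction then 2,3-sigmatropic shift) is selective for the E methyl group of the terminal trisubstituted alkene and should give the E allylic alcohol at C9, the monosubstituted alkene being far less reactive.

Step 5
Reactants: 5 allylic alcohol
Product: 6 (2R,3S)-2-[(3E)-5-bromo-4-methylpent-3-en-1-yl]-2-methyl-3-(prop-2-en-1-yl)oxirane
Conditions: CBr4, PPh3, 2,6-lutidine, CH2Cl2, −20 °C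
Reagents that add atoms: carbon tetrabromide, BrC(Br)(Br)Br
Why: Appel bromination of a primary allylic alcohol at low temperature with a base buffer should proceed without allylic transposition or epoxide opening.

Step 6
Reactants: 6 allylic bromide
Product: 7 (4E)-4-methyl-7-[(2R,3S)-2-methyl-3-(prop-2-en-1-yl)oxiran-2-yl]hept-4-enenitrile
Conditions: CH3CN, n-BuLi, THF, −78 °C; then 6, −78 to −40 °C
Reagents that add atoms: acetonitrile, CC#N
Why: SN2 alkylation of lithioacetonitrile (in excess, to suppress double alkylation) by the primary allylic bromide adds C10 and C11, the trisubstituted epoxide being inert at this temperature.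

Step 7
Reactants: 7 nitrile
Product: 9 (4E)-4-methyl-7-[(2R,3S)-2-methyl-3-(prop-2-en-1-yl)oxiran-2-yl]hept-4-enal, via N-aluminio imine 8 (not isolated)
Conditions: i-Bu2AlH, toluene, −78 °C; then aq. KNaC4H4O6, rt
Reagents that add atoms: water, O
Why: Half-reduction of the nitrile by i-Bu2AlH stops at the N-aluminio imine, which is hydrolysed to the aldehyde on work-up.

Step 8
Reactants: 9 aldehyde
Product: 10 ethyl (2E,6E)-2,6-dimethyl-9-[(2R,3S)-2-methyl-3-(prop-2-en-1-yl)oxiran-2-yl]nona-2,6-dienoate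
Conditions: Ph3P=C(CH3)CO2Et, CH2Cl2, rt to 40 °C
Reagents that add atoms: ethyl 2-(triphenylphosphoranylidene)propanoate, CCOC(=O)C(C)=P(c1ccccc1)(c1ccccc1)c1ccccc1
Why: Wittig olefination with a stabilised ylide should give the E trisubstituted enoate, which supplies C12, its methyl group and C13.

Step 9
Reactants: 10 enoate
Product: 11 (2E,6E)-2,6-dimethyl-9-[(2R,3S)-2-methyl-3-(prop-2-en-1-yl)oxiran-2-yl]nona-2,6-dien-1-ol
Conditions: i-Bu2AlH, CH2Cl2, −78 °C; then aq. KNaC4H4O6
Reagents that add atoms: none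
Why: 1,2-Reduction of the enoate by i-Bu2AlH at −78 °C gives the allylic alcohol and spares the epoxide.

Step 10
Reactants: 11 allylic alcohol
Product: 12 (2S,3R)-3-[(3E,7E)-9-[(4-methoxyphenyl)methoxy]-4,8-dimethylnona-3,7-dien-1-yl]-3-methyl-2-(prop-2-en-1-yl)oxirane
Conditions: NaH, 4-MeOC6H4CH2Cl, Bu4NI (cat.), THF/DMF, 0 °C to rt
Reagents that add atoms: 4-methoxybenzyl chloride, COc1ccc(CCl)cc1
Why: Williamson etherification masks C13–OH with a group that survives acid, organocopper and enolate chemistry and is later removed oxidatively beside the silyl ethers.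

Step 11
Reactants: 12 epoxide
Product: 13 (4S,5S,8E,12E)-14-[(4-methoxyphenyl)methoxy]-5,9,13-trimethyltetradeca-1,8,12-triene-4,5-diol
Conditions: HClO4 (cat.), THF/H2O, 0 °C to rt
Reagents that add atoms: water, O
Why: Acid-catalysed hydrolysis of a trisubstituted epoxide, in which water attacks the tertiary carbon C4 with inversion while the C3–O bond is kept, so that the cis-epoxide from the Z alkene should give the (3S,4S)-diol (locants 4S,5S in the name).

Step 12
Reactants: 13 diol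
Product: 14 (4S,5S,8E,12E)-5-hydroxy-14-[(4-methoxyphenyl)methoxy]-5,9,13-trimethyltetradeca-1,8,12-trien-4-yl prop-2-enoate
Conditions: CH2=CHCOCl, i-Pr2NEt, CH2Cl2, −78 to 0 °C
Reagents that add atoms: acryloyl chloride, C=CC(=O)Cl
Why: O-Acylation should take the secondary C3 hydroxyl and leave the tertiary C4 hydroxyl on steric grounds.

Step 13
Reactants: 14 hydroxy acrylate
Product: 15 (4S,5S,8E,12E)-14-[(4-methoxyphenyl)methoxy]-5,9,13-trimethyl-5-[(triethylsilyl)oxy]tetradeca-1,8,12-trien-4-yl prop-2-enoate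
Conditions: Et3SiOTf, 2,6-lutidine, CH2Cl2, −78 to 0 °C
Reagents that add atoms: triethylsilyl trifluoromethanesulfonate, CC[Si](CC)(CC)OS(=O)(=O)C(F)(F)F
Why: A silyl triflate with a hindered base silylates the tertiary alcohol, which must be masked before the organocopper and enolate steps.

Step 14
Reactants: 15 acrylate
Product: 16 (6S)-6-[(2S,5E,9E)-11-[(4-methoxyphenyl)methoxy]-6,10-dimethyl-2-[(triethylsilyl)oxy]undeca-5,9-dien-2-yl]-5,6-dihydro-2H-pyran-2-one
Conditions: second-generation Grubbs catalyst RuCl2(=CHPh)(PCy3)(H2IMes) (5 mol %), CH2Cl2 (5 mM), 40 °C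
Reagents that add atoms: none
Why: Ring-closing metathesis of the acrylate with the monosubstituted alkene closes the six-membered unsaturated lactone (O–C3–C2–C1=C15–C16) with loss of ethylene, the trisubstituted alkenes being inert.

Step 15
Reactants: 16 unsaturated lactone
Product: 18 (4R,6S)-4-ethenyl-6-[(2S,5E,9E)-11-[(4-methoxyphenyl)methoxy]-6,10-dimethyl-2-[(triethylsilyl)oxy]undeca-5,9-dien-2-yl]oxan-2-one, via silyl ketene acetal 17 (not isolated)
Conditions: CH2=CHMgBr, CuBr·SMe2 (20 mol %), Me3SiCl, THF, −78 °C; then aq. NH4Cl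
Reagents that add atoms: vinylmagnesium bromide, C=C[Mg]Br
Why: Copper-catalysed conjugate addition accelerated by Me3SiCl, in which the vinyl group should attack the half-chair lactone axially on the face opposite the equatorial C3 side chain, setting C1 in the 1,3-trans lactone; the ketene acetal is hydrolysed on work-up.

Step 16
Reactants: 19 ethylene glycol
Product: 20 ethane-1,2-diyl bis(trifluoromethanesulfonate)
Conditions: (CF3SO2)2O, pyridine, CH2Cl2, −78 to 0 °C
Reagents that add atoms: trifluoromethanesulfonic anhydride, O=S(=O)(OS(=O)(=O)C(F)(F)F)C(F)(F)F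
Why: Twofold O-sulfonylation of the diol gives the two-carbon bis-electrophile, which is used directly.

Step 17
Reactants: 18 vinyl lactone (2 equiv); 20 ethane-1,2-diyl bis(trifluoromethanesulfonate)
Product: 23 C2-symmetric bis-lactone 1,2-bis[(3S,4S,6S)-4-ethenyl-6-{(2S,5E,9E)-11-[(4-methoxyphenyl)methoxy]-6,10-dimethyl-2-[(triethylsilyl)oxy]undeca-5,9-dien-2-yl}-2-oxooxan-3-yl]ethane, via lithium enolate 21 (not isolated), via mono-alkylated triflate 22 (not isolated)
Conditions: LiN(i-Pr)2, THF, −78 °C; then 20 (0.5 equiv), −78 to −50 °C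
Reagents that add atoms: none
Why: Twofold C-alkylation of a lactone lithium enolate by a primary alkyl triflate, in which each electrophilic carbon should approach the enolate face opposite the adjacent axial C1 vinyl group and so set C15 and C15′ with the linker trans to vinyl; the high reactivity of the triflate at −78 °C is meant to keep the second intermolecular alkylation ahead of proton transfer.

Step 18
Reactants: 23 bis-lactone
Product: 24 bis(allylic alcohol) 1,2-bis[(3S,4S,6S)-4-ethenyl-6-{(2S,5E,9E)-11-hydroxy-6,10-dimethyl-2-[(triethylsilyl)oxy]undeca-5,9-dien-2-yl}-2-oxooxan-3-yl]ethane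
Conditions: DDQ, CH2Cl2/pH 7 buffer, 0 °C
Reagents that add atoms: none
Why: Oxidative cleavage of the 4-methoxybenzyl ethers by the quinone under buffered conditions leaves the tertiary silyl ethers, lactones and alkenes intact.

Step 19
Reactants: 24 bis(allylic alcohol)
Product: 25 bis(epoxy alcohol) 1,2-bis[(3S,4S,6S)-4-ethenyl-6-{(2S,5E)-8-[(2S,3S)-3-(hydroxymethyl)-3-methyloxiran-2-yl]-6-methyl-2-[(triethylsilyl)oxy]oct-5-en-2-yl}-2-oxooxan-3-yl]ethane
Conditions: Ti(OiPr)4 (20 mol %), L-(+)-diethyl tartrate (26 mol %), t-BuOOH, 4 Å molecular sieves, CH2Cl2, −20 °C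
Reagents that add atoms: tert-butyl hydroperoxide, CC(C)(C)OO
Why: Twofold Sharpless asymmetric epoxidation, in which the L-(+)-tartrate catalyst should convert each E 2-methyl allylic alcohol into the (2S,3S)-epoxy alcohol (11S,12S) under reagent control, leaving the alkenes without an allylic hydroxyl untouched.

Step 20
Reactants: 25 bis(epoxy alcohol)
Product: 26 bis(epoxy aldehyde) 1,2-bis[(3S,4S,6S)-4-ethenyl-6-{(2S,5E)-8-[(2S,3R)-3-formyl-3-methyloxiran-2-yl]-6-methyl-2-[(triethylsilyl)oxy]oct-5-en-2-yl}-2-oxooxan-3-yl]ethane (epoxide geometry unchanged; the descriptor at C12 changes only by priority)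
Conditions: (n-Pr4N)RuO4 (5 mol %), N-methylmorpholine N-oxide, 4 Å molecular sieves, CH2Cl2, rt
Reagents that add atoms: none
Why: Ley–Griffith oxidation under neutral conditions gives the epoxy aldehydes, whose α-carbon C12 is quaternary and cannot epimerise.

Step 21
Reactants: 26 bis(epoxy aldehyde)
Product: 27 bis(vinyl epoxide) 1,2-bis[(3S,4S,6S)-4-ethenyl-6-{(2S,5E)-8-[(2S,3S)-3-ethenyl-3-methyloxiran-2-yl]-6-methyl-2-[(triethylsilyl)oxy]oct-5-en-2-yl}-2-oxooxan-3-yl]ethane
Conditions: Ph3PCH3Br, KN(SiMe3)2, THF, 0 °C; then 26, −78 to 0 °C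
Reagents that add atoms: methyltriphenylphosphonium bromide, C[P+](c1ccccc1)(c1ccccc1)c1ccccc1.[Br-]
Why: Wittig methylenation of the epoxy aldehydes gives the 12-methyl-12-vinyl epoxides, the ylide adding to the aldehydes faster than it can deprotonate the hindered lactone α-positions.

Step 22
Reactants: 27 bis(vinyl epoxide)
Product: 29 13,14,13′,14′-tetradehydro bis-cembranolide 4,4′-bis(triethylsilyl ether) (two 14-membered rings closed; both C13=C14 alkenes drawn E), via mono-macrocycle 28 (not isolated)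
Conditions: second-generation Grubbs catalyst RuCl2(=CHPh)(PCy3)(H2IMes) (2 × 10 mol %), 1,4-benzoquinone (20 mol %), toluene (1 mM), 60 °C, argon purge
Reagents that add atoms: none
Why: Olefin metathesis through ruthenium alkylidene and metallacyclobutane intermediates: the catalyst should load on the unhindered C1 vinyl group of one lactone, add across the vinyl group on C12 of the same half and expel ethylene, and then do the same in the second half (27 to 28 to 29). The closest known reaction type is macrocyclic ring-closing metathesis of two monosubstituted alkenes, one of them a 2-methyl-2-vinyloxirane; each new ring is a 14-membered carbocycle (C1 to C14) closed at C13=C14, and the trisubstituted C7=C8 alkenes, epoxides, silyl ethers and lactones are spectators. No stereocentre is created, and the geometry of the new alkenes is irrelevant because step 23 saturates them. The selectivity needed is the 14-membered closure inside each half over the eight-membered closure between the two C1 vinyl groups (C14–C1–C15–C17–C17′–C15′–C1′–C14′) and over oligomerisation. It rests on the lactone conformation, in which the C3 side chain is equatorial so that the trans C1 vinyl group and the trans C15 arm are diaxial and anti, turning the two vinyl groups away from the linker, and on high dilution. A strained cyclooctene that formed anyway would still carry both vinyl epoxides and could be reopened by an alkylidene formed at C13, so the strain-free bis-macrocycle should be the thermodynamic sink.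

Step 23
Reactants: 29 tetradehydro bis-cembranolide
Product: 30 bis-cembranolide 4,4′-bis(triethylsilyl ether) (15′-deoxy-33 with both C4 hydroxyls silylated)
Conditions: 2,4,6-(i-Pr)3C6H2SO2NHNH2, Et3N, ClCH2CH2Cl, 50 °C
Reagents that add atoms: none
Why: Diimide reduction (concerted syn transfer of two hydrogens), whose rate falls steeply with alkene substitution, should saturate the two disubstituted C13=C14 alkenes and spare the trisubstituted C7=C8 alkenes, the epoxides and the lactones.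

Step 24
Reactants: 30 bis-cembranolide bis(silyl ether)
Product: 32 15′-hydroxy bis-cembranolide 4,4′-bis(triethylsilyl ether) (33 with both C4 hydroxyls silylated), via potassium enolate 31 (not isolated)
Conditions: KN(SiMe3)2 (1.0 equiv), THF, −78 °C; then 2-(benzenesulfonyl)-3-phenyloxaziridine, −78 °C; aq. NH4Cl
Reagents that add atoms: 2-(benzenesulfonyl)-3-phenyloxaziridine, O=S(=O)(c1ccccc1)N1OC1c1ccccc1
Why: Davis oxaziridine hydroxylation of the mono-enolate, in which the oxidant should approach C15′ on the face opposite the adjacent C14′ chain on C1′ (the same face the linker took in step 17), giving the 15′S tertiary alcohol; one equivalent of base limits the reaction to one lactone, so unreacted 30 (to be recycled) and some bis-hydroxylated material are expected beside 32.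

Step 25
Reactants: 32 bis(silyl ether)
Product: 33 target CNP0186476.4
Conditions: HF·pyridine, pyridine, THF, 0 °C to rt
Reagents that add atoms: none
Why: Buffered fluoride cleavage of the two tertiary triethylsilyl ethers should leave the trisubstituted epoxides, the lactones and the tertiary α-hydroxy lactone untouched.

**Compound list**
1 | nerol, (2Z)-3,7-dimethylocta-2,6-dien-1-ol | CC(C)=CCC/C(C)=C\CO | starting material
2 | (2S,3R)-2,3-epoxynerol, [(2S,3R)-3-methyl-3-(4-methylpent-3-en-1-yl)oxiran-2-yl]methanol | CC(C)=CCC[C@@]1(C)O[C@H]1CO | intermediate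
3 | [(2S,3R)-3-methyl-3-(4-methylpent-3-en-1-yl)oxiran-2-yl]methyl 4-methylbenzenesulfonate | CC(C)=CCC[C@@]1(C)O[C@H]1COS(=O)(=O)c2ccc(C)cc2 | intermediate
4 | (2S,3R)-3-methyl-3-(4-methylpent-3-en-1-yl)-2-(prop-2-en-1-yl)oxirane | CC(C)=CCC[C@@]1(C)O[C@H]1CC=C | intermediate
5 | (2E)-2-methyl-5-[(2R,3S)-2-methyl-3-(prop-2-en-1-yl)oxiran-2-yl]pent-2-en-1-ol | OC/C(C)=C/CC[C@@]1(C)O[C@H]1CC=C | intermediate
6 | (2R,3S)-2-[(3E)-5-bromo-4-methylpent-3-en-1-yl]-2-methyl-3-(prop-2-en-1-yl)oxirane | BrC/C(C)=C/CC[C@@]1(C)O[C@H]1CC=C | intermediate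
7 | (4E)-4-methyl-7-[(2R,3S)-2-methyl-3-(prop-2-en-1-yl)oxiran-2-yl]hept-4-enenitrile | N#CCC/C(C)=C/CC[C@@]1(C)O[C@H]1CC=C | intermediate
8 | N-(diisobutylaluminio) imine of 9 | CC(C)C[Al](CC(C)C)N=CCC/C(C)=C/CC[C@@]1(C)O[C@H]1CC=C | intermediate (not isolated)
9 | (4E)-4-methyl-7-[(2R,3S)-2-methyl-3-(prop-2-en-1-yl)oxiran-2-yl]hept-4-enal | O=CCC/C(C)=C/CC[C@@]1(C)O[C@H]1CC=C | intermediate
10 | ethyl (2E,6E)-2,6-dimethyl-9-[(2R,3S)-2-methyl-3-(prop-2-en-1-yl)oxiran-2-yl]nona-2,6-dienoate | CCOC(=O)/C(C)=C/CC/C(C)=C/CC[C@@]1(C)O[C@H]1CC=C | intermediate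
11 | (2E,6E)-2,6-dimethyl-9-[(2R,3S)-2-methyl-3-(prop-2-en-1-yl)oxiran-2-yl]nona-2,6-dien-1-ol | OC/C(C)=C/CC/C(C)=C/CC[C@@]1(C)O[C@H]1CC=C | intermediate
12 | (2S,3R)-3-[(3E,7E)-9-[(4-methoxyphenyl)methoxy]-4,8-dimethylnona-3,7-dien-1-yl]-3-methyl-2-(prop-2-en-1-yl)oxirane | COc1ccc(COC/C(C)=C/CC/C(C)=C/CC[C@@]2(C)O[C@H]2CC=C)cc1 | intermediate
13 | (4S,5S,8E,12E)-14-[(4-methoxyphenyl)methoxy]-5,9,13-trimethyltetradeca-1,8,12-triene-4,5-diol | COc1ccc(COC/C(C)=C/CC/C(C)=C/CC[C@](C)(O)[C@@H](O)CC=C)cc1 | intermediate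
14 | (4S,5S,8E,12E)-5-hydroxy-14-[(4-methoxyphenyl)methoxy]-5,9,13-trimethyltetradeca-1,8,12-trien-4-yl prop-2-enoate | COc1ccc(COC/C(C)=C/CC/C(C)=C/CC[C@](C)(O)[C@@H](OC(=O)C=C)CC=C)cc1 | intermediate
15 | (4S,5S,8E,12E)-14-[(4-methoxyphenyl)methoxy]-5,9,13-trimethyl-5-[(triethylsilyl)oxy]tetradeca-1,8,12-trien-4-yl prop-2-enoate | COc1ccc(COC/C(C)=C/CC/C(C)=C/CC[C@](C)(O[Si](CC)(CC)CC)[C@@H](OC(=O)C=C)CC=C)cc1 | intermediate
16 | (6S)-6-[(2S,5E,9E)-11-[(4-methoxyphenyl)methoxy]-6,10-dimethyl-2-[(triethylsilyl)oxy]undeca-5,9-dien-2-yl]-5,6-dihydro-2H-pyran-2-one | COc1ccc(COC/C(C)=C/CC/C(C)=C/CC[C@](C)(O[Si](CC)(CC)CC)[C@@H]2CC=CC(=O)O2)cc1 | intermediate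
17 | trimethylsilyl ketene acetal of 18 (C15=C16–OSiMe3) | COc1ccc(COC/C(C)=C/CC/C(C)=C/CC[C@](C)(O[Si](CC)(CC)CC)[C@@H]2C[C@@H](C=C)C=C(O[Si](C)(C)C)O2)cc1 | intermediate (not isolated)
18 | (4R,6S)-4-ethenyl-6-[(2S,5E,9E)-11-[(4-methoxyphenyl)methoxy]-6,10-dimethyl-2-[(triethylsilyl)oxy]undeca-5,9-dien-2-yl]oxan-2-one | COc1ccc(COC/C(C)=C/CC/C(C)=C/CC[C@](C)(O[Si](CC)(CC)CC)[C@@H]2C[C@@H](C=C)CC(=O)O2)cc1 | intermediate
19 | ethylene glycol | OCCO | starting material
20 | ethane-1,2-diyl bis(trifluoromethanesulfonate) | O=S(=O)(OCCOS(=O)(=O)C(F)(F)F)C(F)(F)F | intermediate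
21 | lithium enolate of 18 | COc1ccc(COC/C(C)=C/CC/C(C)=C/CC[C@](C)(O[Si](CC)(CC)CC)[C@@H]2C[C@@H](C=C)C=C(O[Li])O2)cc1 | intermediate (not isolated)
22 | 18 carrying a 2-(trifluoromethanesulfonyloxy)ethyl group at C15, trans to the C1 vinyl group | COc1ccc(COC/C(C)=C/CC/C(C)=C/CC[C@](C)(O[Si](CC)(CC)CC)[C@@H]2C[C@@H](C=C)[C@H](CCOS(=O)(=O)C(F)(F)F)C(=O)O2)cc1 | intermediate (not isolated)
23 | C2-symmetric bis-lactone, 1,2-bis[(3S,4S,6S)-4-ethenyl-6-{(2S,5E,9E)-11-[(4-methoxyphenyl)methoxy]-6,10-dimethyl-2-[(triethylsilyl)oxy]undeca-5,9-dien-2-yl}-2-oxooxan-3-yl]ethane | COc1ccc(COC/C(C)=C/CC/C(C)=C/CC[C@](C)(O[Si](CC)(CC)CC)[C@@H]2C[C@@H](C=C)[C@H](CC[C@@H]3C(=O)O[C@H]([C@@](C)(O[Si](CC)(CC)CC)CC/C=C(C)/CC/C=C(C)/COCc4ccc(OC)cc4)C[C@H]3C=C)C(=O)O2)cc1 | intermediate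
24 | bis(allylic alcohol), 23 with C13–OH and C13′–OH free | OC/C(C)=C/CC/C(C)=C/CC[C@](C)(O[Si](CC)(CC)CC)[C@@H]2C[C@@H](C=C)[C@H](CC[C@@H]3C(=O)O[C@H]([C@@](C)(O[Si](CC)(CC)CC)CC/C=C(C)/CC/C=C(C)/CO)C[C@H]3C=C)C(=O)O2 | intermediate
25 | bis(epoxy alcohol), 24 with (11S,12S)- and (11′S,12′S)-epoxides | OC[C@]1(C)O[C@H]1CC/C(C)=C/CC[C@](C)(O[Si](CC)(CC)CC)[C@@H]2C[C@@H](C=C)[C@H](CC[C@@H]3C(=O)O[C@H]([C@@](C)(O[Si](CC)(CC)CC)CC/C=C(C)/CC[C@@H]4O[C@@]4(C)CO)C[C@H]3C=C)C(=O)O2 | intermediate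
26 | bis(epoxy aldehyde), 25 with C13 and C13′ as CHO | O=C[C@]1(C)O[C@H]1CC/C(C)=C/CC[C@](C)(O[Si](CC)(CC)CC)[C@@H]2C[C@@H](C=C)[C@H](CC[C@@H]3C(=O)O[C@H]([C@@](C)(O[Si](CC)(CC)CC)CC/C=C(C)/CC[C@@H]4O[C@@]4(C)C=O)C[C@H]3C=C)C(=O)O2 | intermediate
27 | bis(vinyl epoxide), C2-symmetric bis-lactone with C1/C1′ vinyl groups, (11S,12S)-12-methyl-12-vinyl epoxides and C4/C4′ triethylsilyl ethers | C=C[C@]1(C)O[C@H]1CC/C(C)=C/CC[C@](C)(O[Si](CC)(CC)CC)[C@@H]2C[C@@H](C=C)[C@H](CC[C@@H]3C(=O)O[C@H]([C@@](C)(O[Si](CC)(CC)CC)CC/C=C(C)/CC[C@@H]4O[C@@]4(C)C=C)C[C@H]3C=C)C(=O)O2 | intermediate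
28 | mono-macrocycle, 27 with one 14-membered ring closed at C13=C14 (E) | C/C1=C\CC[C@](C)(O[Si](CC)(CC)CC)[C@@H]2C[C@@H](/C=C/[C@]3(C)O[C@H]3CC1)[C@H](CC[C@@H]4C(=O)O[C@H]([C@@](C)(O[Si](CC)(CC)CC)CC/C=C(C)/CC[C@@H]5O[C@@]5(C)C=C)C[C@H]4C=C)C(=O)O2 | intermediate (not isolated)
29 | 13,14,13′,14′-tetradehydro bis-cembranolide 4,4′-bis(triethylsilyl ether), both new alkenes drawn E | C/C1=C\CC[C@](C)(O[Si](CC)(CC)CC)[C@@H]2C[C@@H](/C=C/[C@]3(C)O[C@H]3CC1)[C@H](CC[C@@H]1C(=O)O[C@H]3C[C@H]1/C=C/[C@]1(C)O[C@H]1CC/C(C)=C/CC[C@]3(C)O[Si](CC)(CC)CC)C(=O)O2 | intermediate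
30 | bis-cembranolide 4,4′-bis(triethylsilyl ether) (15′-deoxy-33, silylated at both C4 hydroxyls) | C/C1=C\CC[C@](C)(O[Si](CC)(CC)CC)[C@@H]2C[C@@H](CC[C@]3(C)O[C@H]3CC1)[C@H](CC[C@@H]1C(=O)O[C@H]3C[C@H]1CC[C@]1(C)O[C@H]1CC/C(C)=C/CC[C@]3(C)O[Si](CC)(CC)CC)C(=O)O2 | intermediate
31 | mono potassium enolate of 30 (C15′=C16′–OK) | C/C1=C\CC[C@](C)(O[Si](CC)(CC)CC)[C@@H]2C[C@@H](CC[C@]3(C)O[C@H]3CC1)[C@H](CCC1=C(O[K])O[C@H]3C[C@H]1CC[C@]1(C)O[C@H]1CC/C(C)=C/CC[C@]3(C)O[Si](CC)(CC)CC)C(=O)O2 | intermediate (not isolated)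
32 | 15′-hydroxy bis-cembranolide 4,4′-bis(triethylsilyl ether) (33 silylated at both C4 hydroxyls) | C/C1=C\CC[C@](C)(O[Si](CC)(CC)CC)[C@@H]2C[C@@H](CC[C@]3(C)O[C@H]3CC1)[C@H](CC[C@@]1(O)C(=O)O[C@H]3C[C@H]1CC[C@]1(C)O[C@H]1CC/C(C)=C/CC[C@]3(C)O[Si](CC)(CC)CC)C(=O)O2 | intermediate
33 | CNP0186476.4 | C/C1=C\CC[C@](C)(O)[C@@H]2C[C@@H](CC[C@]3(C)O[C@H]3CC1)[C@H](CC[C@@]1(O)C(=O)O[C@H]3C[C@H]1CC[C@]1(C)O[C@H]1CC/C(C)=C/CC[C@]3(C)O)C(=O)O2 | target

**Totals and risks**

Total step count: 25. Longest linear sequence: 24 steps (steps 1–15 and 17–25, from nerol); step 16 is a one-step side branch.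

Steps most likely to fail:

1. Step 22. The alkylidene formed at one C1 vinyl group may close onto the other C1 vinyl group across the linker (eight-membered ring) or onto a vinyl epoxide of another molecule, so that cyclooctene and oligomers form faster than the two 14-membered rings. Fallback: close each ring before the halves are joined, setting out from 18 and returning at 30. Quinone cleavage of the 4-methoxybenzyl ether of 18 would give allylic alcohol F1. Sharpless epoxidation with L-(+)-diethyl tartrate would give epoxy alcohol F2, and (n-Pr4N)RuO4 with N-methylmorpholine N-oxide epoxy aldehyde F3. Methylenation with Ph3P=CH2 would give vinyl epoxide F4, in which the single C1 vinyl group has only the 14-membered closure open to it. Ring-closing metathesis would then give didehydro macrolide F5 and diimide reduction saturated macrolide F6. Its lithium enolate F7 would be alkylated twice by 20, through mono-alkylated triflate F8 and anti to the C14 chain, to reach 30.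

2. Step 17. Proton transfer from the mono-alkylated triflate to unreacted enolate may be followed by three-membered ring closure to a spiro-cyclopropane; loss of triflate from 20 by elimination and O-alkylation are further drains. Fallback: put the linker in before the lactones exist, setting out from 13 and returning at 23. Ethyl 2-(bromomethyl)acrylate would be homocoupled with zinc to diethyl 2,5-dimethylenehexanedioate F9 and saponified to 2,5-dimethylenehexanedioic acid F10. Esterification of F10 with two equivalents of 13 at the secondary hydroxyl (N,N′-dicyclohexylcarbodiimide, 4-(dimethylamino)pyridine) would give bis-ester F11, and Et3SiOTf bis(silyl ether) F12. Twofold ring-closing metathesis (same ruthenium catalyst, toluene, 80 °C) would give bis-pentenolide F13 with C15=C1 alkenes and the linker in place. Twofold copper-mediated vinyl addition with Me3SiCl would give bis(silyl ketene acetal) F14, whose protonation leads to 23. In this variant C15 is set by protonation and not by alkylation, so the lactone α-centres would have to be equilibrated with DBU and 23 separated from its C15 epimers.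

3. Step 24. Proton exchange between the mono-enolate and the second lactone may erase site control and lead to over-oxidation, and the flexible bicyclic enolate may discriminate its faces poorly. Fallback: hydroxylate before the macrocycles are closed, setting out from 27 and returning at 32. One equivalent of KN(SiMe3)2 would convert 27 into potassium enolate F15, and the oxaziridine would give mono-hydroxy bis(vinyl epoxide) F16, on a monocyclic lactone whose axial C1 vinyl group is the control element already used in step 17. The twofold ring-closing metathesis of step 22 would then run through either mono-macrocycle, with the ring closed in the unhydroxylated half (mono-macrocycle F17) or in the hydroxylated half (mono-macrocycle F18), to hydroxy tetradehydro compound F19. Diimide reduction as in step 23 would give 32.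

**Further compounds**
F1 | step 22 | (4R,6S)-4-ethenyl-6-[(2S,5E,9E)-11-hydroxy-6,10-dimethyl-2-[(triethylsilyl)oxy]undeca-5,9-dien-2-yl]oxan-2-one | OC/C(C)=C/CC/C(C)=C/CC[C@](C)(O[Si](CC)(CC)CC)[C@@H]1C[C@@H](C=C)CC(=O)O1
F2 | step 22 | (4R,6S)-4-ethenyl-6-[(2S,5E)-8-[(2S,3S)-3-(hydroxymethyl)-3-methyloxiran-2-yl]-6-methyl-2-[(triethylsilyl)oxy]oct-5-en-2-yl]oxan-2-one | OC[C@]1(C)O[C@H]1CC/C(C)=C/CC[C@](C)(O[Si](CC)(CC)CC)[C@@H]2C[C@@H](C=C)CC(=O)O2
F3 | step 22 | epoxy aldehyde, F2 with C13 as CHO | O=C[C@]1(C)O[C@H]1CC/C(C)=C/CC[C@](C)(O[Si](CC)(CC)CC)[C@@H]2C[C@@H](C=C)CC(=O)O2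
F4 | step 22 | monomeric vinyl epoxide, F3 with C13 as CH=CH2 | C=C[C@]1(C)O[C@H]1CC/C(C)=C/CC[C@](C)(O[Si](CC)(CC)CC)[C@@H]2C[C@@H](C=C)CC(=O)O2
F5 | step 22 | monomeric 13,14-didehydro cembranolide 4-triethylsilyl ether | C/C1=C\CC[C@](C)(O[Si](CC)(CC)CC)[C@@H]2C[C@@H](/C=C/[C@]3(C)O[C@H]3CC1)CC(=O)O2
F6 | step 22 | monomeric cembranolide 4-triethylsilyl ether (one half of 30 with C15 as CH2) | C/C1=C\CC[C@](C)(O[Si](CC)(CC)CC)[C@@H]2C[C@@H](CC[C@]3(C)O[C@H]3CC1)CC(=O)O2
F7 | step 22 | lithium enolate of F6 | C/C1=C\CC[C@](C)(O[Si](CC)(CC)CC)[C@@H]2C[C@@H](CC[C@]3(C)O[C@H]3CC1)C=C(O[Li])O2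
F8 | step 22 | F6 carrying a 2-(trifluoromethanesulfonyloxy)ethyl group at C15, trans to C14 | C/C1=C\CC[C@](C)(O[Si](CC)(CC)CC)[C@@H]2C[C@@H](CC[C@]3(C)O[C@H]3CC1)[C@H](CCOS(=O)(=O)C(F)(F)F)C(=O)O2
F9 | step 17 | diethyl 2,5-dimethylenehexanedioate | C=C(CCC(=C)C(=O)OCC)C(=O)OCC
F10 | step 17 | 2,5-dimethylenehexanedioic acid | C=C(CCC(=C)C(=O)O)C(=O)O
F11 | step 17 | bis-ester of F10 with the C3 hydroxyl of two molecules of 13 | COc1ccc(COC/C(C)=C/CC/C(C)=C/CC[C@](C)(O)[C@H](CC=C)OC(=O)C(=C)CCC(=C)C(=O)O[C@@H](CC=C)[C@@](C)(O)CC/C=C(C)/CC/C=C(C)/COCc2ccc(OC)cc2)cc1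
F12 | step 17 | F11 with both C4 hydroxyls as triethylsilyl ethers | COc1ccc(COC/C(C)=C/CC/C(C)=C/CC[C@](C)(O[Si](CC)(CC)CC)[C@H](CC=C)OC(=O)C(=C)CCC(=C)C(=O)O[C@@H](CC=C)[C@@](C)(O[Si](CC)(CC)CC)CC/C=C(C)/CC/C=C(C)/COCc2ccc(OC)cc2)cc1
F13 | step 17 | bis-pentenolide, two 5,6-dihydro-2H-pyran-2-ones joined at their α-carbons by CH2CH2 | COc1ccc(COC/C(C)=C/CC/C(C)=C/CC[C@](C)(O[Si](CC)(CC)CC)[C@@H]2CC=C(CCC3=CC[C@@H]([C@@](C)(O[Si](CC)(CC)CC)CC/C=C(C)/CC/C=C(C)/COCc4ccc(OC)cc4)OC3=O)C(=O)O2)cc1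
F14 | step 17 | bis(trimethylsilyl ketene acetal) of 23 | COc1ccc(COC/C(C)=C/CC/C(C)=C/CC[C@](C)(O[Si](CC)(CC)CC)[C@@H]2C[C@@H](C=C)C(CCC3=C(O[Si](C)(C)C)O[C@H]([C@@](C)(O[Si](CC)(CC)CC)CC/C=C(C)/CC/C=C(C)/COCc4ccc(OC)cc4)C[C@H]3C=C)=C(O[Si](C)(C)C)O2)cc1
F15 | step 24 | mono potassium enolate of 27 | C=C[C@]1(C)O[C@H]1CC/C(C)=C/CC[C@](C)(O[Si](CC)(CC)CC)[C@@H]2C[C@@H](C=C)[C@H](CCC3=C(O[K])O[C@H]([C@@](C)(O[Si](CC)(CC)CC)CC/C=C(C)/CC[C@@H]4O[C@@]4(C)C=C)C[C@H]3C=C)C(=O)O2
F16 | step 24 | 27 with a hydroxyl at C15′ (OH trans to the C1′ vinyl group) | C=C[C@]1(C)O[C@H]1CC/C(C)=C/CC[C@](C)(O[Si](CC)(CC)CC)[C@@H]2C[C@@H](C=C)[C@H](CC[C@@]3(O)C(=O)O[C@H]([C@@](C)(O[Si](CC)(CC)CC)CC/C=C(C)/CC[C@@H]4O[C@@]4(C)C=C)C[C@H]3C=C)C(=O)O2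
F17 | step 24 | F16 with the 14-membered ring closed in the unhydroxylated half | C/C1=C\CC[C@](C)(O[Si](CC)(CC)CC)[C@@H]2C[C@@H](/C=C/[C@]3(C)O[C@H]3CC1)[C@H](CC[C@@]4(O)C(=O)O[C@H]([C@@](C)(O[Si](CC)(CC)CC)CC/C=C(C)/CC[C@@H]5O[C@@]5(C)C=C)C[C@H]4C=C)C(=O)O2
F18 | step 24 | F16 with the 14-membered ring closed in the hydroxylated half | C=C[C@]1(C)O[C@H]1CC/C(C)=C/CC[C@](C)(O[Si](CC)(CC)CC)[C@@H]2C[C@@H](C=C)[C@H](CC[C@@]1(O)C(=O)O[C@H]3C[C@H]1/C=C/[C@]1(C)O[C@H]1CC/C(C)=C/CC[C@]3(C)O[Si](CC)(CC)CC)C(=O)O2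
F19 | step 24 | 15′-hydroxy-29 | C/C1=C\CC[C@](C)(O[Si](CC)(CC)CC)[C@@H]2C[C@@H](/C=C/[C@]3(C)O[C@H]3CC1)[C@H](CC[C@@]1(O)C(=O)O[C@H]3C[C@H]1/C=C/[C@]1(C)O[C@H]1CC/C(C)=C/CC[C@]3(C)O[Si](CC)(CC)CC)C(=O)O2
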